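Each pyranone ring C of this 2',8''-biflavanone is read as the adduct of a formyl C–H bond across a 1-aryl-1-aryloxyethene, because C3 (C3'') is a bare CH2 lying between the ring A ketone C4 (C4'') and the O1-bearing benzylic stereocentre C2 (C2''). Everything rests on cutting C3–C4 and C3''–C4''. One rhodium-catalysed, enantioselective twofold intramolecular hydroacylation closes both rings C and sets C2 and C2'' as S under neutral conditions, when all C–O bonds and the biaryl bond already exist. Its precursor is a biaryl dialdehyde without stereocentres that carries two α-aryloxystyrene enol ethers, made by ester methylenation and joined by Negishi coupling.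

Key step: step 13

Numbering: unit 1 has C2–C8a and ring B C1'–C6'. Unit 2 has C2''–C8a'' and ring B C1'''–C6'''. Rings A, B and C are named per unit.

Assumption: the structure fixes C2 and C2'' as S and gives no descriptor for the tetra-ortho-substituted C2'–C8'' axis, so the axis is treated as unspecified, and rotamers about it are separated by chromatography only if they prove stable.

Step 1
Reactants: 1 2,4,6-trihydroxybenzaldehyde
Product: 2 2,6-dihydroxy-4-methoxybenzaldehyde
Conditions: Me2SO4 (1.0 equiv), K2CO3 (1.0 equiv), acetone, rt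
Reagents that add atoms: dimethyl sulfate COS(=O)(=O)OC
Why: Williamson-type O-methylation, in which the 4-OH, the only hydroxyl not tied to the formyl oxygen by a hydrogen bond and the most acidic one, should react first with one equivalent of base and electrophile.

Step 2
Reactants: 2 2,6-dihydroxy-4-methoxybenzaldehyde
Product: 3 2-(benzyloxy)-6-hydroxy-4-methoxybenzaldehyde
Conditions: BnBr (1.0 equiv), K2CO3 (1.0 equiv), DMF, rt
Reagents that add atoms: benzyl bromide BrCc1ccccc1
Why: Williamson etherification of one of two equivalent hydroxyls, after which the remaining hydroxyl is held in a strong hydrogen bond to the formyl oxygen and should resist a second benzylation.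

Step 3
Reactants: 3 2-(benzyloxy)-6-hydroxy-4-methoxybenzaldehyde
Product: 4 6-(benzyloxy)-2-hydroxy-3-iodo-4-methoxybenzaldehyde
Conditions: NIS (1.0 equiv), TFA (cat.), MeCN, 0 °C
Reagents that add atoms: N-iodosuccinimide O=C1CCC(=O)N1I
Why: Electrophilic aromatic iodination, expected at the position between the free hydroxyl and the methoxy group because it is ortho to the strongest donor and less crowded than the position flanked by OBn and OMe, as is known for 2-hydroxy-4,6-dialkoxyaryl carbonyl compounds.

Step 4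
Reactants: 4 6-(benzyloxy)-2-hydroxy-3-iodo-4-methoxybenzaldehyde; 5 4-(benzyloxy)-3,5-dimethoxybenzoic acid
Product: 6 3-(benzyloxy)-2-formyl-6-iodo-5-methoxyphenyl 4-(benzyloxy)-3,5-dimethoxybenzoate
Conditions: DIC, DMAP (cat.), CH2Cl2, rt
Reagents that add atoms: none
Why: Steglich esterification, in which the acylpyridinium ion formed with DMAP is reactive enough to acylate the hindered, hydrogen-bonded phenol flanked by iodine and the formyl group.

Step 5
Reactants: 6 3-(benzyloxy)-2-formyl-6-iodo-5-methoxyphenyl 4-(benzyloxy)-3,5-dimethoxybenzoate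
Product: 7 3-(benzyloxy)-2-(1,3-dioxolan-2-yl)-6-iodo-5-methoxyphenyl 4-(benzyloxy)-3,5-dimethoxybenzoate
Conditions: (TMSOCH2)2, TMSOTf (cat.), CH2Cl2, −78 to −20 °C, then pyridine
Reagents that add atoms: 1,2-bis(trimethylsilyloxy)ethane C[Si](C)(C)OCCO[Si](C)(C)C
Why: Noyori acetalisation under aprotic conditions, which masks the aldehyde against the titanium carbene of step 6 without exposing the activated aryl ester to an alcohol solvent.

Step 6
Reactants: 7 3-(benzyloxy)-2-(1,3-dioxolan-2-yl)-6-iodo-5-methoxyphenyl 4-(benzyloxy)-3,5-dimethoxybenzoate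
Product: 8 2-[6-(benzyloxy)-2-({1-[4-(benzyloxy)-3,5-dimethoxyphenyl]ethenyl}oxy)-3-iodo-4-methoxyphenyl]-1,3-dioxolane
Conditions: Cp2TiMe2 (3 equiv), toluene, 75 °C, dark
Reagents that add atoms: dimethyltitanocene [CH3-].[CH3-].[Ti+4].c1cc[cH-]c1.c1cc[cH-]c1
Why: Petasis methylenation, a known way from aryl benzoates to 1-aryl-1-aryloxyethenes, in which Cp2Ti=CH2 formed on heating converts the ester C=O into C=CH2 and leaves acetal, benzyl ethers and aryl iodide untouched.

Step 7
Reactants: 9 2-bromo-3,4-dimethoxybenzaldehyde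
Product: 10 2-bromo-3,4-dimethoxybenzoic acid
Conditions: NaClO2, NaH2PO4, 2-methyl-2-butene, t-BuOH/H2O, rt
Reagents that add atoms: sodium chlorite [Na+].[O-]Cl=O
Why: Pinnick oxidation, which takes the aryl aldehyde to the acid under buffered conditions while 2-methyl-2-butene traps the hypochlorous acid that could chlorinate the dimethoxyarene.

Step 8
Reactants: 10 2-bromo-3,4-dimethoxybenzoic acid; 3 2-(benzyloxy)-6-hydroxy-4-methoxybenzaldehyde
Product: 11 3-(benzyloxy)-2-formyl-5-methoxyphenyl 2-bromo-3,4-dimethoxybenzoate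
Conditions: DIC, DMAP (cat.), CH2Cl2, rt
Reagents that add atoms: none
Why: Steglich esterification of the chelated phenol of 3 through the DMAP-derived acylpyridinium ion, which tolerates the free aldehyde and the aryl bromide.

Step 9
Reactants: 11 3-(benzyloxy)-2-formyl-5-methoxyphenyl 2-bromo-3,4-dimethoxybenzoate
Product: 12 3-(benzyloxy)-2-(1,3-dioxolan-2-yl)-5-methoxyphenyl 2-bromo-3,4-dimethoxybenzoate
Conditions: (TMSOCH2)2, TMSOTf (cat.), CH2Cl2, −78 to −20 °C, then pyridine
Reagents that add atoms: 1,2-bis(trimethylsilyloxy)ethane C[Si](C)(C)OCCO[Si](C)(C)C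
Why: Noyori acetalisation as in step 5, which masks the aldehyde for the methylenation and for the organolithium of step 11.

Step 10
Reactants: 12 3-(benzyloxy)-2-(1,3-dioxolan-2-yl)-5-methoxyphenyl 2-bromo-3,4-dimethoxybenzoate
Product: 13 2-[2-(benzyloxy)-6-{[1-(2-bromo-3,4-dimethoxyphenyl)ethenyl]oxy}-4-methoxyphenyl]-1,3-dioxolane
Conditions: Cp2TiMe2 (3 equiv), toluene, 75 °C, dark
Reagents that add atoms: dimethyltitanocene [CH3-].[CH3-].[Ti+4].c1cc[cH-]c1.c1cc[cH-]c1
Why: Petasis methylenation as in step 6, with the ortho bromide slowing but not blocking the approach of the small titanium methylidene to the ester carbonyl.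

Step 11
Reactants: 13 2-[2-(benzyloxy)-6-{[1-(2-bromo-3,4-dimethoxyphenyl)ethenyl]oxy}-4-methoxyphenyl]-1,3-dioxolane; 8 2-[6-(benzyloxy)-2-({1-[4-(benzyloxy)-3,5-dimethoxyphenyl]ethenyl}oxy)-3-iodo-4-methoxyphenyl]-1,3-dioxolane
Product: 16 2',8''-linked biaryl bis(dioxolane) bis(enol ether), via aryllithium 14 (not isolated), via arylzinc chloride 15 (not isolated)
Conditions: n-BuLi, THF, −78 °C; ZnCl2, −78 °C to rt; 8, Pd2(dba)3 (2.5 mol %), RuPhos (10 mol %), THF/NMP, 70 °C
Reagents that add atoms: none
Why: Negishi coupling, in which bromine–lithium exchange at −78 °C outruns any deprotonation, the arylzinc tolerates acetals and enol ethers under base-free conditions, and zerovalent palladium with the bulky biaryl phosphine is a known system for tetra-ortho-substituted biaryls, the new axis forming without control.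

Step 12
Reactants: 16 2',8''-linked biaryl bis(dioxolane) bis(enol ether)
Product: 17 2',8''-linked biaryl dialdehyde bis(enol ether)
Conditions: PPTS (0.2 equiv), acetone/H2O 10:1, 0 °C to rt
Reagents that add atoms: water O
Why: Specific-acid-catalysed acetal hydrolysis, selective because each dioxolane ionises to an oxocarbenium ion stabilised by three ring oxygens far faster than the weakly basic aryl enol ethers are protonated at carbon, and because each aldehyde set free lowers the donor strength of the neighbouring aryloxy group further.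

Step 13
Reactants: 17 2',8''-linked biaryl dialdehyde bis(enol ether)
Product: 18 (2S,2''S)-5,5'',4'''-tris(benzyloxy)-7,3',4',7'',3''',5'''-hexamethoxy-2',8''-biflavanone
Conditions: [Rh(cod)Cl]2 (5 mol %), DTBM-SEGPHOS (10 mol %, its enantiomer chosen for the S,S product), NaB[3,5-(CF3)2C6H3]4 (10 mol %), THF, 60 °C
Reagents that add atoms: none
Why: Proposed new method: the cationic monovalent rhodium bisphosphine complex should bind each enol ether C=C, add oxidatively into the neighbouring formyl C–H bond to give an acyl hydride of trivalent rhodium, deliver the hydride to the internal alkene carbon (C2 or C2'') and close C3–C4 and C3''–C4'' by reductive elimination. The closest known reaction type is the endo- and enantioselective rhodium-catalysed intramolecular hydroacylation of 2-(2-substituted allyl)benzaldehydes to 3-substituted 1-tetralones, of which each half of 17 is the oxa analogue (O1 for the benzylic CH2), supported by the known hydroacylation of N-(1-substituted vinyl)indole-2-carbaldehydes, whereas aryl enol ethers have not been shown as acceptors. Each ring C closes in the 6-endo-trig mode through a seven-membered rhodacycle, since 5-exo closure would require a tertiary alkylrhodium at the fully substituted C2. C2 and C2'' are both controlled by the chiral ligand, which should steer hydride to the Re face of each alkene carbon (S in both units, the ligand enantiomer that does so being fixed first on a monomeric model), and two catalyst-controlled events in one molecule should raise the enantiomeric purity of the S,S product at the cost of separable mixed diastereomers. The step needs endo regioselectivity, insertion faster than decarbonylation and β-aryloxide elimination, and pairing of each formyl group with its own alkene, and the substrate secures these through 1,1-disubstituted alkenes that lack allylic hydrogens, through the ortho O1 tether that holds alkene and formyl C–H together, and through the distance between the two units.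

Step 14
Reactants: 18 (2S,2''S)-5,5'',4'''-tris(benzyloxy)-7,3',4',7'',3''',5'''-hexamethoxy-2',8''-biflavanone
Product: 19 (2S,2''S)-5,5'',4'''-trihydroxy-7,3',4',7'',3''',5'''-hexamethoxy-2',8''-biflavanone (CNP0229789.1)
Conditions: H2 (1 atm), Pd/C, EtOAc/THF, rt
Reagents that add atoms: none
Why: Hydrogenolysis of the three aryl benzyl ethers under neutral conditions, which flavanone ketones and C2–O1 bonds are known to survive and in which no base or Lewis acid is present that could open ring C and scramble C2 or C2''.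

Compound list

1 | 2,4,6-trihydroxybenzaldehyde | O=Cc1c(O)cc(O)cc1O | starting material
2 | 2,6-dihydroxy-4-methoxybenzaldehyde | COc1cc(O)c(C=O)c(O)c1 | intermediate
3 | 2-(benzyloxy)-6-hydroxy-4-methoxybenzaldehyde | COc1cc(O)c(C=O)c(OCc2ccccc2)c1 | intermediate
4 | 6-(benzyloxy)-2-hydroxy-3-iodo-4-methoxybenzaldehyde | COc1cc(OCc2ccccc2)c(C=O)c(O)c1I | intermediate
5 | 4-(benzyloxy)-3,5-dimethoxybenzoic acid | COc1cc(C(=O)O)cc(OC)c1OCc1ccccc1 | starting material
6 | 3-(benzyloxy)-2-formyl-6-iodo-5-methoxyphenyl 4-(benzyloxy)-3,5-dimethoxybenzoate | COc1cc(OCc2ccccc2)c(C=O)c(OC(=O)c2cc(OC)c(OCc3ccccc3)c(OC)c2)c1I | intermediate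
7 | 3-(benzyloxy)-2-(1,3-dioxolan-2-yl)-6-iodo-5-methoxyphenyl 4-(benzyloxy)-3,5-dimethoxybenzoate | COc1cc(OCc2ccccc2)c(C2OCCO2)c(OC(=O)c2cc(OC)c(OCc3ccccc3)c(OC)c2)c1I | intermediate
8 | 2-[6-(benzyloxy)-2-({1-[4-(benzyloxy)-3,5-dimethoxyphenyl]ethenyl}oxy)-3-iodo-4-methoxyphenyl]-1,3-dioxolane | COc1cc(OCc2ccccc2)c(C2OCCO2)c(OC(=C)c2cc(OC)c(OCc3ccccc3)c(OC)c2)c1I | intermediate
9 | 2-bromo-3,4-dimethoxybenzaldehyde | COc1ccc(C=O)c(Br)c1OC | starting material
10 | 2-bromo-3,4-dimethoxybenzoic acid | COc1ccc(C(=O)O)c(Br)c1OC | intermediate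
11 | 3-(benzyloxy)-2-formyl-5-methoxyphenyl 2-bromo-3,4-dimethoxybenzoate | COc1cc(OCc2ccccc2)c(C=O)c(c1)OC(=O)c1ccc(OC)c(OC)c1Br | intermediate
12 | 3-(benzyloxy)-2-(1,3-dioxolan-2-yl)-5-methoxyphenyl 2-bromo-3,4-dimethoxybenzoate | COc1cc(OCc2ccccc2)c(C2OCCO2)c(c1)OC(=O)c1ccc(OC)c(OC)c1Br | intermediate
13 | 2-[2-(benzyloxy)-6-{[1-(2-bromo-3,4-dimethoxyphenyl)ethenyl]oxy}-4-methoxyphenyl]-1,3-dioxolane | COc1cc(OCc2ccccc2)c(C2OCCO2)c(c1)OC(=C)c1ccc(OC)c(OC)c1Br | intermediate
14 | aryllithium from 13 (Li in place of Br) | COc1cc(OCc2ccccc2)c(C2OCCO2)c(c1)OC(=C)c1ccc(OC)c(OC)c1[Li] | intermediate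
15 | arylzinc chloride from 14 (ZnCl in place of Li) | COc1cc(OCc2ccccc2)c(C2OCCO2)c(c1)OC(=C)c1ccc(OC)c(OC)c1[Zn]Cl | intermediate
16 | biaryl bis(dioxolane) bis(enol ether): the bromine-bearing carbon of 13 joined to the iodine-bearing carbon of 8 | COc1cc(OCc2ccccc2)c(C2OCCO2)c(c1)OC(=C)c1ccc(OC)c(OC)c1-c1c(OC)cc(OCc2ccccc2)c(C2OCCO2)c1OC(=C)c1cc(OC)c(OCc2ccccc2)c(OC)c1 | intermediate
17 | biaryl dialdehyde bis(enol ether): 16 with both dioxolanes replaced by formyl groups | COc1cc(OCc2ccccc2)c(C=O)c(c1)OC(=C)c1ccc(OC)c(OC)c1-c1c(OC)cc(OCc2ccccc2)c(C=O)c1OC(=C)c1cc(OC)c(OCc2ccccc2)c(OC)c1 | intermediate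
18 | (2S,2''S)-5,5'',4'''-tris(benzyloxy)-7,3',4',7'',3''',5'''-hexamethoxy-2',8''-biflavanone | COc1cc(OCc4ccccc4)c2c(c1)O[C@H](c1ccc(OC)c(OC)c1-c1c(OC)cc(OCc4ccccc4)c3c1O[C@H](c1cc(OC)c(OCc4ccccc4)c(OC)c1)CC3=O)CC2=O | intermediate
19 | (2S,2''S)-5,5'',4'''-trihydroxy-7,3',4',7'',3''',5'''-hexamethoxy-2',8''-biflavanone | COc1cc(O)c2c(c1)O[C@H](c1ccc(OC)c(OC)c1-c1c(OC)cc(O)c3c1O[C@H](c1cc(OC)c(O)c(OC)c1)CC3=O)CC2=O | target

Total steps: 14. Longest linear sequence: 10 steps (steps 1–6 and 11–14).

Steps most likely to fail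

**Step 13.**
- What may go wrong:
  - Alkene insertion may be slow at the two crowded enol ethers that flank the axis.
  - The acyl rhodium hydride may decarbonylate.
  - β-Aryloxide elimination may occur from the alkylrhodium.
  - Exo insertion may compete with endo insertion.
  - Facial selectivity may be poor for the rotamer of the axis that is mismatched with the ligand.
- Fallback: ring closure is separated from asymmetric induction, using known chemistry. It sets out from 17 and comes back at 18.
  - A thiol-catalysed radical-chain hydroacylation (tert-dodecanethiol, 1,1'-azobis(cyclohexanecarbonitrile), toluene, reflux) lets each aroyl radical add 6-endo to the CH2 terminus. This closes the same two bonds without stereocontrol and gives the stereorandom tribenzyl biflavanone F1.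
  - DDQ in dioxane dehydrogenates both rings C to the tribenzyl biflavone F2.
  - A copper hydride asymmetric conjugate reduction of the chromone type then sets C2 and C2'' and gives 18. The conditions are Cu(OAc)2, the DTBM-SEGPHOS enantiomer that leads to S, (EtO)2MeSiH, t-BuOH and toluene.

**Step 11.**
- What may go wrong: transmetalation and reductive elimination may be slow between two large partners with four ortho substituents, so that protodemetalation and homocoupling take over.
- Fallback: the coupling is moved to a smaller nucleophile and the enol ether of unit 1 is built afterwards. It sets out from 10, 8 and 12 and comes back at 16.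
  - Acid 10 is esterified (MeI, K2CO3, DMF) to methyl 2-bromo-3,4-dimethoxybenzoate F3.
  - Miyaura borylation (B2pin2, Pd(dppf)Cl2, KOAc, dioxane) gives the pinacol boronate F4.
  - Suzuki–Miyaura coupling with iodide 8 (Pd(OAc)2, SPhos, K3PO4, toluene/H2O) gives the biaryl methyl ester F5.
  - LiOH gives the biaryl acid F6.
  - Saponification of 12 (LiOH, THF/H2O) supplies the dioxolane phenol F7.
  - Steglich esterification of the two gives the biaryl aryl ester F8, and Petasis methylenation leads to 16.

**Step 12.**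
- What may go wrong: the enol ethers may be protonated at carbon and lost by hydrolysis, or the transient oxocarbenium ion may be captured by the neighbouring alkene.
- Fallback: both formyl groups are carried at the alcohol oxidation level. They are then set free by fluoride and a neutral oxidant, and no cation ever forms beside an enol ether. It sets out from 6 and 11 and comes back at 17.
  - Rhodium-catalysed hydrosilylation (Et3SiH, RhCl(PPh3)3, toluene) passes through no free alkoxide and should not trigger acyl migration. It turns 6 into the iodo ester triethylsilyl ether F9 and 11 into the bromo ester triethylsilyl ether F10.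
  - Petasis methylenation gives the iodo enol ether silyl ether F11 and the bromo enol ether silyl ether F12.
  - Bromine–lithium exchange gives the aryllithium F13, ZnCl2 gives the arylzinc chloride F14, and Negishi coupling with the iodide gives the biaryl bis(silyl ether) F15.
  - TBAF in THF gives the biaryl bis(benzylic alcohol) F16, and MnO2 in CH2Cl2 gives 17.

Further compounds

F1 | step 13 | stereorandom tribenzyl biflavanone (18 without defined C2 and C2'') | COc1cc(OCc4ccccc4)c2c(c1)OC(c1ccc(OC)c(OC)c1-c1c(OC)cc(OCc4ccccc4)c3c1OC(c1cc(OC)c(OCc4ccccc4)c(OC)c1)CC3=O)CC2=O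
F2 | step 13 | tribenzyl biflavone (C2=C3 and C2''=C3'') | COc1cc(OCc4ccccc4)c2c(c1)OC(c1ccc(OC)c(OC)c1-c1c(OC)cc(OCc4ccccc4)c3c1OC(c1cc(OC)c(OCc4ccccc4)c(OC)c1)=CC3=O)=CC2=O
F3 | step 11 | methyl 2-bromo-3,4-dimethoxybenzoate | COC(=O)c1ccc(OC)c(OC)c1Br
F4 | step 11 | methyl 3,4-dimethoxy-2-(4,4,5,5-tetramethyl-1,3,2-dioxaborolan-2-yl)benzoate | COC(=O)c1ccc(OC)c(OC)c1B1OC(C)(C)C(C)(C)O1
F5 | step 11 | biaryl methyl ester | COC(=O)c1ccc(OC)c(OC)c1-c1c(OC)cc(OCc2ccccc2)c(C2OCCO2)c1OC(=C)c1cc(OC)c(OCc2ccccc2)c(OC)c1
F6 | step 11 | biaryl acid | OC(=O)c1ccc(OC)c(OC)c1-c1c(OC)cc(OCc2ccccc2)c(C2OCCO2)c1OC(=C)c1cc(OC)c(OCc2ccccc2)c(OC)c1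
F7 | step 11 | 3-(benzyloxy)-2-(1,3-dioxolan-2-yl)-5-methoxyphenol | COc1cc(O)c(C2OCCO2)c(OCc2ccccc2)c1
F8 | step 11 | biaryl aryl ester | COc1cc(OCc2ccccc2)c(C2OCCO2)c(c1)OC(=O)c1ccc(OC)c(OC)c1-c1c(OC)cc(OCc2ccccc2)c(C2OCCO2)c1OC(=C)c1cc(OC)c(OCc2ccccc2)c(OC)c1
F9 | step 12 | iodo ester triethylsilyl ether | COc1cc(OCc2ccccc2)c(CO[Si](CC)(CC)CC)c(OC(=O)c2cc(OC)c(OCc3ccccc3)c(OC)c2)c1I
F10 | step 12 | bromo ester triethylsilyl ether | COc1cc(OCc2ccccc2)c(CO[Si](CC)(CC)CC)c(c1)OC(=O)c1ccc(OC)c(OC)c1Br
F11 | step 12 | iodo enol ether silyl ether | COc1cc(OCc2ccccc2)c(CO[Si](CC)(CC)CC)c(OC(=C)c2cc(OC)c(OCc3ccccc3)c(OC)c2)c1I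
F12 | step 12 | bromo enol ether silyl ether | COc1cc(OCc2ccccc2)c(CO[Si](CC)(CC)CC)c(c1)OC(=C)c1ccc(OC)c(OC)c1Br
F13 | step 12 | aryllithium | COc1cc(OCc2ccccc2)c(CO[Si](CC)(CC)CC)c(c1)OC(=C)c1ccc(OC)c(OC)c1[Li]
F14 | step 12 | arylzinc chloride | COc1cc(OCc2ccccc2)c(CO[Si](CC)(CC)CC)c(c1)OC(=C)c1ccc(OC)c(OC)c1[Zn]Cl
F15 | step 12 | biaryl bis(silyl ether) | COc1cc(OCc2ccccc2)c(CO[Si](CC)(CC)CC)c(c1)OC(=C)c1ccc(OC)c(OC)c1-c1c(OC)cc(OCc2ccccc2)c(CO[Si](CC)(CC)CC)c1OC(=C)c1cc(OC)c(OCc2ccccc2)c(OC)c1
F16 | step 12 | biaryl bis(benzylic alcohol) | COc1cc(OCc2ccccc2)c(CO)c(c1)OC(=C)c1ccc(OC)c(OC)c1-c1c(OC)cc(OCc2ccccc2)c(CO)c1OC(=C)c1cc(OC)c(OCc2ccccc2)c(OC)c1
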